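**Plan**

Numbering: oxolane O1, C2 (aryl), C3 (C9H2OH), C4 (C7'(=O)Ar), C5H2. Retrosynthesis: the C7' ketone and the C4 centre go back to an exocyclic C4=C7' arylidene and C9 to an ester; then the C2–C3 ring bond is cut, then the O1–C2 benzyl ether bond and the C3 diazo group, and last the C4=C7' alkene (Stobbe).
Forward: the Stobbe condensation joins C7'=C4 to C3–C9 and C5, etherification brings in O1–C2, diazo transfer arms C3, and the only ring closes when C2–C3 forms.
Enabling feature: the C2–H bond is flanked by an electron-rich aryl ring and O1 and sits five atoms from C3 (C3–C4–C5–O1–C2), and C3 can be a carbene carbon held between the C9 ester and the C4=C7' alkene.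
Stereochemistry: C2 and C3 (cis) come from the chiral dirhodium carboxylate in the insertion; C4 is set last by thermodynamic epimerisation next to the C7' ketone, trans to the C3 side chain.

Key step: step 7

Abbreviation: Ar = 3,4,5-trimethoxyphenyl; atom labels as in the plan.
Assumption: the route is written for the enantiomer of the leucinate catalyst that delivers the (2S,3R) insertion product; the sense of induction is read off the first run.

**Route**

Step 1
Reactants: 1 dimethyl succinate; 2 3,4,5-trimethoxybenzaldehyde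
Product: 3 (E)-3-(methoxycarbonyl)-4-Ar-but-3-enoic acid
Conditions: NaOMe, MeOH, reflux; then aq. HCl
Reagents that add atoms: none
Why: Stobbe condensation: the succinate enolate adds to the aldehyde, the aldolate lactonises and the lactone opens by elimination, which should give the half-ester with the aryl group trans to the conjugated ester (E) and the two carboxyl groups differentiated; no stereocentre is formed.

Step 2
Reactants: 3 (E)-3-(methoxycarbonyl)-4-Ar-but-3-enoic acid
Product: 4 4-tert-butyl 1-methyl (E)-2-(Ar-methylidene)butanedioate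
Conditions: t-BuOC(=NH)CCl3, CH2Cl2/cyclohexane, rt
Reagents that add atoms: tert-butyl 2,2,2-trichloroacetimidate, CC(C)(C)OC(=N)C(Cl)(Cl)Cl
Why: Esterification by O-alkylation with a trichloroacetimidate, which the carboxylic acid itself activates by protonation; the tert-butyl ester is chosen because it resists the next reduction and later lactonisation.

Step 3
Reactants: 4 4-tert-butyl 1-methyl (E)-2-(Ar-methylidene)butanedioate
Product: 5 tert-butyl (E)-3-(hydroxymethyl)-4-Ar-but-3-enoate
Conditions: i-Bu2AlH (2.2 equiv), CH2Cl2, −78 °C; aq. potassium sodium tartrate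
Reagents that add atoms: none
Why: Chemoselective 1,2-reduction of an ester with i-Bu2AlH: the conjugated methyl ester should go to the allylic alcohol at −78 °C while the hindered tert-butyl ester is left, and the tert-butyl group keeps the new hydroxy ester from lactonising.

Step 4
Reactants: 6 3,4,5-trimethoxybenzyl alcohol
Product: 7 3,4,5-trimethoxybenzyl 2,2,2-trichloroacetimidate
Conditions: Cl3CCN, DBU (cat.), CH2Cl2, 0 °C
Reagents that add atoms: trichloroacetonitrile, N#CC(Cl)(Cl)Cl
Why: Base-catalysed addition of the alcohol to trichloroacetonitrile (trichloroacetimidate formation), routine for benzylic alcohols.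

Step 5
Reactants: 5 tert-butyl (E)-3-(hydroxymethyl)-4-Ar-but-3-enoate; 7 3,4,5-trimethoxybenzyl 2,2,2-trichloroacetimidate
Product: 8 tert-butyl (E)-3-[(3,4,5-trimethoxybenzyloxy)methyl]-4-Ar-but-3-enoate
Conditions: TMSOTf (5 mol%), CH2Cl2, −30 °C
Reagents that add atoms: none
Why: Acid-catalysed O-benzylation with a trichloroacetimidate: the activated imidate transfers the electron-rich benzyl group to the primary alcohol without base, so neither lactonisation through an alkoxide nor migration of the alkene can take place.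

Step 6
Reactants: 8 tert-butyl (E)-3-[(3,4,5-trimethoxybenzyloxy)methyl]-4-Ar-but-3-enoate
Product: 9 tert-butyl (E)-2-diazo-3-[(3,4,5-trimethoxybenzyloxy)methyl]-4-Ar-but-3-enoate
Conditions: p-ABSA, DBU, MeCN, 0 °C
Reagents that add atoms: 4-acetamidobenzenesulfonyl azide (p-ABSA), CC(=O)Nc1ccc(cc1)S(=O)(=O)N=[N+]=[N-]
Why: Regitz diazo transfer: DBU forms the ester dienolate at the methylene between ester and alkene, which takes up N2 from the sulfonyl azide, as is routine for 3-alkenoates on the way to alkenyl diazoacetates; the alkene stays in conjugation with the aryl ring.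

Step 7
Reactants: 9 tert-butyl (E)-2-diazo-3-[(3,4,5-trimethoxybenzyloxy)methyl]-4-Ar-but-3-enoate
Product: 10 tert-butyl (2S,3R,4E)-2-Ar-4-(Ar-methylidene)oxolane-3-carboxylate
Conditions: Rh2(PTTL)4 [dirhodium tetrakis(N-phthaloyl-tert-leucinate)] (1 mol%, enantiomer chosen for the (2S,3R) ester), toluene, −60 °C, slow addition of 9
Reagents that add atoms: none
Why: Loss of N2 from 9 on the dirhodium core (divalent rhodium) gives a donor/acceptor carbenoid at C3, stabilised by the C4=C7' alkene and the ester, which inserts in a concerted, hydride-transfer-like manner into the C2–H bond next to the electron-rich aryl ring and O1. The closest known reaction is the enantioselective intramolecular insertion of aryldiazoacetate-derived carbenoids into benzylic ether C–H bonds, which gives cis-2-aryl-2,3-dihydrobenzofuran-3-carboxylates with the same phthalimido-carboxylate catalysts; here an alkenyl donor replaces the aryl donor and the tether carries the sp3 carbon C5. The oxolane closes by 1,5-insertion through a five-membered transition state (C3–C4–C5–O1–C2), forming the C2–C3 bond. C2 and C3 are both set by the catalyst: its chiral carboxylate pocket selects one face of the carbenoid and one of the two enantiotopic benzylic hydrogens, which should give the cis ester under kinetic control. The step needs chemoselectivity for this C–H bond over attack of the carbenoid on the aryl ring that sits cis to it on the alkene, cyclopropene formation and 1,2-hydride shift; the five-atom placement of the doubly activated C–H bond, the absence of hydrogen on C4, low temperature and a non-polar solvent are meant to secure it.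

Step 8
Reactants: 10 tert-butyl (2S,3R,4E)-2-Ar-4-(Ar-methylidene)oxolane-3-carboxylate
Product: 11 [(2S,3S,4E)-2-Ar-4-(Ar-methylidene)oxolan-3-yl]methanol
Conditions: i-Bu2AlH (3 equiv), CH2Cl2, −78 to −20 °C; aq. potassium sodium tartrate
Reagents that add atoms: none
Why: Ester reduction with i-Bu2AlH, a Lewis-acidic and non-basic hydride, carried out directly on the insertion product so that the C3 hydrogen (alpha to the ester and allylic) can neither epimerise nor let the alkene move into the ring; C2 and C3 are unchanged.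

Step 9
Reactants: 11 [(2S,3S,4E)-2-Ar-4-(Ar-methylidene)oxolan-3-yl]methanol
Product: 12 tert-butyldimethylsilyl ether of 11
Conditions: TBSCl, imidazole, DMF, rt
Reagents that add atoms: tert-butyldimethylsilyl chloride (TBSCl), CC(C)(C)[Si](C)(C)Cl
Why: Silyl ether protection of the primary alcohol, which prevents the C9 hydroxyl from closing onto the later C7' ketone as a bicyclic hemiketal that would hold C4 in the cis form.

Step 10
Reactants: 12 tert-butyldimethylsilyl ether of 11
Product: 14 (2S,3S,4S)-3-[(tert-butyldimethylsilyloxy)methyl]-4-[(S)-hydroxy(Ar)methyl]-2-Ar-oxolane, via benzylic alkylborane 13 (not isolated)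
Conditions: BH3·THF, THF, 0 °C to rt; then aq. NaOH, H2O2, 0 °C
Reagents that add atoms: borane–tetrahydrofuran, B.C1CCOC1 (boron of 13); hydrogen peroxide, OO (hydroxyl oxygen of 14)
Why: Hydroboration–oxidation: boron should go to C7', the less substituted alkene carbon and the one remote from the allylic ring oxygen, by syn addition from the face opposite the C3 side chain, and oxidation with retention gives the carbinol; the C4 and C7' configurations formed here are provisional, since C7' is oxidised and C4 equilibrated in the next two steps.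

Step 11
Reactants: 14 (2S,3S,4S)-3-[(tert-butyldimethylsilyloxy)methyl]-4-[(S)-hydroxy(Ar)methyl]-2-Ar-oxolane
Product: 15 (2S,3S,4S)-3-[(tert-butyldimethylsilyloxy)methyl]-4-(3,4,5-trimethoxybenzoyl)-2-Ar-oxolane (all-cis)
Conditions: Dess–Martin periodinane, CH2Cl2, rt
Reagents that add atoms: none
Why: Dess–Martin oxidation of the secondary benzylic alcohol to the aryl ketone under neutral conditions that touch neither the silyl ether nor the benzylic ring ether.

Step 12
Reactants: 15 (2S,3S,4S)-3-[(tert-butyldimethylsilyloxy)methyl]-4-(3,4,5-trimethoxybenzoyl)-2-Ar-oxolane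
Product: 16 (2S,3S,4R)-3-[(tert-butyldimethylsilyloxy)methyl]-4-(3,4,5-trimethoxybenzoyl)-2-Ar-oxolane
Conditions: DBU (0.3 equiv), CH2Cl2, rt
Reagents that add atoms: none
Why: Base-mediated epimerisation through the ketone enolate: C4 should equilibrate to the isomer with the aroyl group trans to the C3 side chain, which relieves the crowding of the all-cis ring, while C2 and C3 bear no acidic hydrogen.

Step 13
Reactants: 16 (2S,3S,4R)-3-[(tert-butyldimethylsilyloxy)methyl]-4-(3,4,5-trimethoxybenzoyl)-2-Ar-oxolane
Product: 17 (2S,3S,4R)-3-(hydroxymethyl)-4-(3,4,5-trimethoxybenzoyl)-2-Ar-oxolane (target)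
Conditions: HF·pyridine, pyridine, THF, 0 °C to rt
Reagents that add atoms: none
Why: Fluoride-mediated desilylation under buffered, weakly acidic conditions that do not enolise the ketone, so the trans C4 configuration is kept; the trans hydroxy ketone cannot close to a cis-fused hemiketal.

**Compound list**

1 | dimethyl succinate | COC(=O)CCC(=O)OC | starting material
2 | 3,4,5-trimethoxybenzaldehyde | O=Cc1cc(OC)c(OC)c(OC)c1 | starting material
3 | (E)-3-(methoxycarbonyl)-4-(3,4,5-trimethoxyphenyl)but-3-enoic acid | COC(=O)/C(CC(=O)O)=C/c1cc(OC)c(OC)c(OC)c1 | intermediate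
4 | 4-tert-butyl 1-methyl (E)-2-(3,4,5-trimethoxybenzylidene)butanedioate | COC(=O)/C(CC(=O)OC(C)(C)C)=C/c1cc(OC)c(OC)c(OC)c1 | intermediate
5 | tert-butyl (E)-3-(hydroxymethyl)-4-(3,4,5-trimethoxyphenyl)but-3-enoate | CC(C)(C)OC(=O)C/C(CO)=C\c1cc(OC)c(OC)c(OC)c1 | intermediate
6 | 3,4,5-trimethoxybenzyl alcohol | OCc1cc(OC)c(OC)c(OC)c1 | starting material
7 | 3,4,5-trimethoxybenzyl 2,2,2-trichloroacetimidate | N=C(OCc1cc(OC)c(OC)c(OC)c1)C(Cl)(Cl)Cl | intermediate
8 | tert-butyl (E)-3-[(3,4,5-trimethoxybenzyloxy)methyl]-4-(3,4,5-trimethoxyphenyl)but-3-enoate | CC(C)(C)OC(=O)C/C(COCc1cc(OC)c(OC)c(OC)c1)=C\c1cc(OC)c(OC)c(OC)c1 | intermediate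
9 | tert-butyl (E)-2-diazo-3-[(3,4,5-trimethoxybenzyloxy)methyl]-4-(3,4,5-trimethoxyphenyl)but-3-enoate | CC(C)(C)OC(=O)C(=[N+]=[N-])/C(COCc1cc(OC)c(OC)c(OC)c1)=C\c1cc(OC)c(OC)c(OC)c1 | intermediate
10 | tert-butyl (2S,3R,4E)-2-(3,4,5-trimethoxyphenyl)-4-(3,4,5-trimethoxybenzylidene)oxolane-3-carboxylate | CC(C)(C)OC(=O)[C@H]1[C@@H](c2cc(OC)c(OC)c(OC)c2)OC/C1=C/c1cc(OC)c(OC)c(OC)c1 | intermediate
11 | [(2S,3S,4E)-2-(3,4,5-trimethoxyphenyl)-4-(3,4,5-trimethoxybenzylidene)oxolan-3-yl]methanol | OC[C@H]1[C@@H](c2cc(OC)c(OC)c(OC)c2)OC/C1=C/c1cc(OC)c(OC)c(OC)c1 | intermediate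
12 | tert-butyldimethylsilyl ether of 11 | CC(C)(C)[Si](C)(C)OC[C@H]1[C@@H](c2cc(OC)c(OC)c(OC)c2)OC/C1=C/c1cc(OC)c(OC)c(OC)c1 | intermediate
13 | monoalkylborane from syn addition of B–H to 12 (BH2 on C7', hydrogen on C4, both on the face opposite the C3 side chain) | B[C@H](c1cc(OC)c(OC)c(OC)c1)[C@@H]2CO[C@H](c3cc(OC)c(OC)c(OC)c3)[C@@H]2CO[Si](C)(C)C(C)(C)C | intermediate
14 | (2S,3S,4S)-3-[(tert-butyldimethylsilyloxy)methyl]-4-[(S)-hydroxy(3,4,5-trimethoxyphenyl)methyl]-2-(3,4,5-trimethoxyphenyl)oxolane | O[C@H](c1cc(OC)c(OC)c(OC)c1)[C@@H]2CO[C@H](c3cc(OC)c(OC)c(OC)c3)[C@@H]2CO[Si](C)(C)C(C)(C)C | intermediate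
15 | (2S,3S,4S)-3-[(tert-butyldimethylsilyloxy)methyl]-4-(3,4,5-trimethoxybenzoyl)-2-(3,4,5-trimethoxyphenyl)oxolane | COc1cc(C(=O)[C@@H]2CO[C@H](c3cc(OC)c(OC)c(OC)c3)[C@@H]2CO[Si](C)(C)C(C)(C)C)cc(OC)c1OC | intermediate
16 | (2S,3S,4R)-3-[(tert-butyldimethylsilyloxy)methyl]-4-(3,4,5-trimethoxybenzoyl)-2-(3,4,5-trimethoxyphenyl)oxolane | COc1cc(C(=O)[C@H]2CO[C@H](c3cc(OC)c(OC)c(OC)c3)[C@@H]2CO[Si](C)(C)C(C)(C)C)cc(OC)c1OC | intermediate
17 | (2S,3S,4R)-3-(hydroxymethyl)-4-(3,4,5-trimethoxybenzoyl)-2-(3,4,5-trimethoxyphenyl)oxolane | COc1cc(C(=O)[C@H]2CO[C@H](c3cc(OC)c(OC)c(OC)c3)[C@@H]2CO)cc(OC)c1OC | target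

**Count and risks**

Total steps: 13. Longest linear sequence: 12 steps (steps 1–3 and 5–13, from 1 and 2).

1. Step 7. The carbenoid may be diverted: attack on the aryl ring that sits cis to it on the alkene, closure to a cyclopropene, or loss of cis and enantiofacial control. The fallback sets out from half-ester 3 and returns at silyl ether 12; it builds C2–C3 by an auxiliary-controlled aldol reaction and closes the ring at O1–C5. The acid of 3 is coupled (pivaloyl chloride, Et3N, LiCl) with (S)-4-benzyloxazolidin-2-one to give the imide F1. Its MgCl2-catalysed anti-aldol reaction with aldehyde 2 (Et3N, TMSCl, EtOAc) should give the silylated anti adduct F2, the chelated enolate fixing C3 and the anti course fixing C2. Acidic methanol frees the hydroxy imide F3, which lactonises onto the neighbouring conjugated methyl ester to the cis lactone imide F4. NaBH4 in wet THF removes the auxiliary to give the hydroxy lactone F5, TBSCl gives the silyl ether lactone F6, and i-Bu2AlH opens it to the diol F7. Cyclodehydration through the primary allylic alcohol (PPh3, diisopropyl azodicarboxylate; Mitsunobu conditions) leaves C2 untouched and gives 12.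

2. Step 5. Under acid the tert-butyl group may be lost with lactonisation of the hydroxy ester, the allylic alcohol may ionise, or the electron-rich imidate may rearrange or alkylate itself. The fallback sets out from alcohol 5 and returns at ether 8: alkylation with commercial 3,4,5-trimethoxybenzyl bromide and Ag2O in CH2Cl2 in the dark forms the ether by halide abstraction under neutral conditions and makes step 4 unnecessary; no compound outside the list is formed (F0).

3. Step 10. Boron may be delivered to the ring carbon C4 instead of C7', or addition to the hindered trisubstituted alkene may stall. The fallback sets out from 12 and returns at ketone 15: dihydroxylation (OsO4 cat., N-methylmorpholine N-oxide, acetone/water) from the face opposite the C3 side chain gives the diol F8. Oxidation of its secondary benzylic hydroxyl (SO3·pyridine, DMSO, Et3N) gives the tertiary hydroxy ketone F9. SmI2 in THF/MeOH at −78 °C cleaves the C4–O bond next to the ketone, and protonation of the samarium enolate gives 15; any 16 formed alongside is the next compound of the route, and step 12 converges both.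

Further compounds
F1 | step 7 | (S)-4-benzyl-3-[(E)-3-(methoxycarbonyl)-4-(3,4,5-trimethoxyphenyl)but-3-enoyl]oxazolidin-2-one | COC(=O)/C(CC(=O)N1[C@@H](Cc2ccccc2)COC1=O)=C/c1cc(OC)c(OC)c(OC)c1
F2 | step 7 | anti-aldol adduct of F1 and 2 as trimethylsilyl ether (C2 S, C3 R) | COC(=O)/C(=C/c1cc(OC)c(OC)c(OC)c1)[C@@H](C(=O)N1[C@@H](Cc2ccccc2)COC1=O)[C@@H](c1cc(OC)c(OC)c(OC)c1)O[Si](C)(C)C
F3 | step 7 | free hydroxy imide from F2 (C2 S, C3 R) | COC(=O)/C(=C/c1cc(OC)c(OC)c(OC)c1)[C@@H](C(=O)N1[C@@H](Cc2ccccc2)COC1=O)[C@@H](c1cc(OC)c(OC)c(OC)c1)O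
F4 | step 7 | (S)-4-benzyl-3-{[(2S,3R,4E)-5-oxo-2-(3,4,5-trimethoxyphenyl)-4-(3,4,5-trimethoxybenzylidene)oxolan-3-yl]carbonyl}oxazolidin-2-one | O=C(N1[C@@H](Cc2ccccc2)COC1=O)[C@H]1[C@@H](c2cc(OC)c(OC)c(OC)c2)OC(=O)/C1=C/c1cc(OC)c(OC)c(OC)c1
F5 | step 7 | C5-oxo (lactone) analogue of 11 | OC[C@H]1[C@@H](c2cc(OC)c(OC)c(OC)c2)OC(=O)/C1=C/c1cc(OC)c(OC)c(OC)c1
F6 | step 7 | C5-oxo (lactone) analogue of 12 | CC(C)(C)[Si](C)(C)OC[C@H]1[C@@H](c2cc(OC)c(OC)c(OC)c2)OC(=O)/C1=C/c1cc(OC)c(OC)c(OC)c1
F7 | step 7 | ring-opened diol of F6: (E)-allylic C5 alcohol, benzylic C2 alcohol, C9 silyl ether | OC/C(=C/c1cc(OC)c(OC)c(OC)c1)[C@@H](CO[Si](C)(C)C(C)(C)C)[C@@H](c1cc(OC)c(OC)c(OC)c1)O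
F0 | step 5 | none | none
F8 | step 10 | C4,C7'-diol from syn dihydroxylation of 12 | O[C@H](c1cc(OC)c(OC)c(OC)c1)[C@]2(O)CO[C@H](c3cc(OC)c(OC)c(OC)c3)[C@@H]2CO[Si](C)(C)C(C)(C)C
F9 | step 10 | C4-hydroxy C7'-ketone from F8 | O=C(c1cc(OC)c(OC)c(OC)c1)[C@]2(O)CO[C@H](c3cc(OC)c(OC)c(OC)c3)[C@@H]2CO[Si](C)(C)C(C)(C)C
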